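You read these flasks at 50 h, later than the last ochre reading at 15.0 h, so first ask where the L goes, then what becomes of G afterwards.

| setting | ochre | summer | autumn | dawn | spring |
|---|---|---|---|---|---|
| L | 0.22 M | 0.22 M | 0.22 M | 0.22 M | 0.22 M |
| D | 1.7 equiv | 1.10 equiv | 1.10 equiv | 1.10 equiv | 1.10 equiv |
| temperature | 55 °C | 55 °C | 15 °C |  | 35 °C |
| remark | run made earlier |  |  | at 55 °C until 10 h, from then on at 15 °C |  |
| time |  | 50 h | 50 h | 50 h | 50 h |

ochre run (percent of the L charged)

| time / h | G / % | L / % |
|---|---|---|
| 1.33 | 24.3 | 27.7 |
| 2.00 | 27.6 | 15.6 |
| 3.00 | 29.3 | 6.3 |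
| 4.00 | 28.9 | 3.9 |
| 6.00 | 26.3 | 0.7 |
| 10.0 | 24.4 | 0 |
| 15.0 | 22.2 | 0.1 |

(scatter of a reading: 0.5 percentage points)

- the earlier runs do not show what temperature does; that part of a forecast is a guess

1. the flask with the highest amount of G, in percent of the L charged ("all alike" if they lie within 1.5 percentage points) (summer / autumn / dawn / spring / all alike)
2. final G, as a percentage of the L charged, in summer
3. final G, as a percentage of the L charged, in autumn
4. final G, as a percentage of the L charged, in dawn
5. final G, as a percentage of the L charged, in spring

At the first ochre reading, at 1.33 h, the L used is 72.3% of the charge. G stands at 24.3%, and the other 48.0% has gone elsewhere. The ratio of the two, 0.506, is the odds between the two branches. Now assume that making G takes D while the other loss of L does not; ochre, with its one charge of D, cannot test this. The odds then grow in step with D, so dividing by the ochre charge gives 0.298: the branching odds per equivalent of D, a selectivity factor for 55 °C and 0.22 M of L.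

Take dawn, hot until 10 h. Ochre had 0.7% of L left at 6.00 h, and I assume dawn, with less D, comes close to that by the change. At 1.10 equiv the odds are 0.328, so the share of used L that becomes G is 24.7%. G then wastes: ochre falls from 29.3% at 3.00 h to 24.4% at 10.0 h, a factor of 0.833, which brings dawn to 20.5% at the change. I assume the cold stretch at 15 °C adds little loss, so that is my number for dawn. For autumn and spring the readings give me no number, since temperature is a guess there.

One link can be tried again: the reading behind the odds. The reading at 2.00 h gives odds of 0.486, hence a share of 23.9% and 19.9% for dawn, beside my 20.5%. Both figures carry the same factor 0.833 and the same assumption on D, so this tests the choice of reading and leaves the factor unchecked.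

The forecast named dawn as the best flask, with summer 17%, autumn 20%, dawn 25% and spring 24%, reasoning that “cooling at 10 h largely freezes the decay”. Its dawn is higher than mine.

The flasks end with G at 14.6% in summer, 25.8% in autumn, 18.0% in dawn and 32.2% in spring, so spring holds the most.

    2 L → Z (k = 0.105 /M/h, Ea = 61.0 kJ/mol)
    G ⇌ Q (K = 1.70, k = 0.00406 /h, Ea = 106 kJ/mol, ΔH = −37.0 kJ/mol)
    L + D → G (k = 0.210 /M/h, Ea = 64.0 kJ/mol)
    L → E (k = 0.0465 /h, Ea = 102 kJ/mol)
    (constants at 35 °C)

In dawn, G stood at 18.2% at 10.0 h, lower than my 20.5%, and at 18.0% at 50.0 h. G and Q together end at 24.9% in dawn, against the share of 24.7% from the odds. For the neighbour of dawn charged with 4.40 equiv of D, the odds per equivalent give 1.31, a share of 56.7%, and that neighbour ends with G and Q together at 58.3%.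

All runs were generated by integration for substances that don't exist; the scatter is artificial.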